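Of the starting material lost in the north-east run between 6.00 min and 12.0 min, 24.6% appeared as target, and that interval passes a conversion of 20%. This figure, target gained per starting material lost, is the target share of the loss.

in all of them: free catalyst 0.30 mM

| run | starting material | solid reagent | remark |
|---|---|---|---|
| south-east | 0.034 M | 0.20 M | run made earlier |
| west | 0.075 M | 0.20 M | run made earlier |
| north-east | 0.050 M | 0.40 M | run made earlier |
| flask | 0.050 M | 0.200 M |  |

| run | time / min | target / % | starting material / % |
|---|---|---|---|
| south-east | 2.50 | 0 | 94.5 |
| south-east | 4.00 | 0.9 | 91.2 |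
| south-east | 6.00 | 2.3 | 86.6 |
| south-east | 8.00 | 2.6 | 82.2 |
| south-east | 12.0 | 4.9 | 74.4 |
| south-east | 20.0 | 8.9 | 61.0 |
| south-east | 30.0 | 13.9 | 49.0 |
| west | 4.00 | 0.3 | 91.4 |
| west | 8.00 | 2.0 | 83.3 |
| west | 12.0 | 2.8 | 75.5 |
| west | 15.0 | 4.3 | 71.3 |
| west | 20.0 | 5.6 | 64.0 |
| west | 25.0 | 7.5 | 57.8 |
| west | 30.0 | 9.1 | 52.4 |
| north-east | 6.00 | 1.4 | 86.9 |
| north-east | 12.0 | 4.3 | 75.1 |
| north-east | 20.0 | 7.8 | 62.6 |
| north-east | 25.0 | 9.5 | 56.4 |
| north-east | 30.0 | 11.2 | 50.3 |

(standard deviation of a reading: 0.3 percentage points)

- as a solid, counted per litre of solution: solid reagent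
- what was read earlier has a scatter of 0.3 percentage points, one standard deviation
- at the start none of the solid reagent is in solution
- what has gone from starting material into another species counts as reacted, even if it can come back
- no earlier run changes the charge of free catalyst; that part of a forecast is a guess

- apparent order in free catalyst when 20% of the starting material are converted (percent change of the rate of making target for one percent more free catalyst charged)
- factor on the rate of making target when 20% of the starting material are converted if free catalyst is charged twice over

The earlier runs look contradictory. The west run was charged with about twice the starting material of the south-east run, yet at 30.0 min they keep a similar 52.4% and 49.0%, while target stands at 9.1% and 13.9%. As concentrations, c(target) is 6.82 mM against 4.73 mM, an order in the charge of 0.465. Both readings can stand because target takes a quarter of the loss, and the remainder keeps a first-order pace of its own.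

No earlier run changes the charge of free catalyst, so the readings give no order in it, and the reckoning here turns to the time instead. If the remainder of the loss stays unchanged, even a full doubling of the rate of making target multiplies the time to 20% by just 0.803. The forecast gives an order of 0.8 (0.45 to 1.05) and a factor of 1.75 (1.35 to 2.1), from “a near-saturated, catalyst-limited turnover, which points to order near 1”.

The flask gives an order of 0.69 and a factor of 1.52.

    partner + free catalyst ⇌ catalyst intermediate A (K = 10.0 L mol⁻¹, k = 14.0 L mol⁻¹ s⁻¹)
    starting material + catalyst intermediate A ⇌ catalyst intermediate B (K = 300 L mol⁻¹, k = 21.0 L mol⁻¹ s⁻¹)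
    catalyst intermediate B → free catalyst + target (k = 5.10 s⁻¹)
    starting material ⇌ dormant form (K = 1.70, k = 3.60 × 10⁻⁴ s⁻¹)
    solid reagent ⇌ partner, rate k5*(cs5 - [partner]) while solid is left; crystals form when [partner] > cs5 (solubility = 4.20 mM, k = 0.00260 s⁻¹)

At 25.0 min the flask holds 34.4% as dormant form against 9.62% as target. Put into the target share, the factor 1.52 gives a time factor of 0.887, and the flask with twice the free catalyst takes 0.915 of the 9.37 min that this flask needs.

The runs are simulated with made-up constants; noise was put on by code.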